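**Plan**

- Locants used for every compound: C1 = angular carbon carrying a methyl; C2, C3 = cyclopentane methylenes; C4 = cyclopentane methine holding the side chain; C5 = angular carbon carrying the bridge oxygen; C6, C7 = ethano unit; C8 = methyl-substituted carbon bonded to the ether oxygen; C9 = hydroxyl-bearing carbon; C10 = methylene linking C9 to C1; C11, C12 = methine and oxymethylene of the side chain.
- Retrosynthetic cuts, in order: the C12–O vanillate ester, the C8–O bond of the C5–O–C8 bridge, the C8–C9 bond of the seven-membered ring, then C5–C6, C4–C11 and C1–C10 on a purchased cyclopentanone.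
- Forward: the cyclopentane ring is bought; C1 is made quaternary, the side chain is attached at C4, the C6–C8 arm is added to the C5 ketone, the seven-membered carbocycle closes at C8–C9, the oxygen bridge closes the tetrahydrofuran ring, and the ester comes last.
- Enabling feature: C8 bears a methyl and the ether oxygen and is bonded to the carbinol carbon C9. C8 can therefore be the carbon of a 2-iodoalkene (its =CH2 is the latent methyl) and C9 an aldehyde, held on the two cis arms of the cyclopentanol ring C1–C5.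
- Stereochemistry: C1 from Pd/PHOX decarboxylative allylation; C11 and C4 from Ir–phosphoramidite crotylation; C5 from organocerium addition anti to the C4 branch; C8 from the geometry of the bridge; C9 from an equilibrating Meerwein–Ponndorf–Verley reduction.

Key step: step 13

Remarks on the chemistry:
- The C5 hydroxyl is carried free through the ring closure. It is trans to the C1 acetaldehyde arm, so no lactol can form, and it is the nucleophile of step 14.
- The ring closure is assumed to give both C9 epimers. Compounds 23, 24 and 25 are written without a configuration at C9, and both epimers are processed together until step 15 merges them.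
- The ligand antipodes in steps 3 and 7 are those that give the configurations drawn; for step 3 this should be (R)-t-BuPHOX by analogy with the six-membered series.

**Route**

Step 1
Reactants: 1 2-methylcyclopentan-1-one
Product: 2 trimethyl[(2-methylcyclopent-1-en-1-yl)oxy]silane
Conditions: TMSCl, NaI, Et3N, MeCN, rt; distillation
Reagents that add atoms: chlorotrimethylsilane, C[Si](C)(C)Cl
Why: Silylation under equilibrating conditions (Me3SiI formed in the flask, amine base) should give the thermodynamic tetrasubstituted silyl enol ether, which fixes the enolate regiochemistry at the methyl-bearing carbon (future C1); no stereocenter is formed.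

Step 2
Reactants: 2 trimethyl[(2-methylcyclopent-1-en-1-yl)oxy]silane; 3 allyl chloroformate
Product: 5 allyl 2-methylcyclopent-1-en-1-yl carbonate, via lithium 2-methylcyclopent-1-en-1-olate 4 (not isolated)
Conditions: MeLi, THF, 0 °C; then TMEDA, 3, −78 °C to rt
Reagents that add atoms: none
Why: Si–O cleavage by MeLi releases the regiodefined lithium enolate without equilibration, and O-acylation by the hard chloroformate at low temperature should give the allyl enol carbonate.

Step 3
Reactants: 5 allyl 2-methylcyclopent-1-en-1-yl carbonate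
Product: 6 (R)-2-methyl-2-(prop-2-en-1-yl)cyclopentan-1-one
Conditions: Pd2(dba)3 (2.5 mol %), (R)-t-BuPHOX (6 mol %), THF, 25 °C
Reagents that add atoms: none
Why: Decarboxylative asymmetric allylic alkylation of Tsuji–Trost type (ionisation by zerovalent palladium, loss of CO2, recombination of enolate and allyl within the chiral P,N-ligand sphere) should set the quaternary centre C1 as R by ligand-controlled choice of the enolate face.

Step 4
Reactants: 6 (R)-2-methyl-2-(prop-2-en-1-yl)cyclopentan-1-one
Product: 8 (R)-2-(2,2-dimethoxyethyl)-2-methylcyclopentan-1-one, via keto aldehyde 7 (not isolated)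
Conditions: O3, CH2Cl2/MeOH, −78 °C; Me2S, to rt; then p-TsOH·H2O (cat.), MeOH, rt; NaHCO3 work-up
Reagents that add atoms: methanol, CO
Why: Ozonolysis cleaves the only alkene to the C9 aldehyde, and acid-catalysed acetalisation in methanol should be selective for the aldehyde over the hindered ketone flanked by the quaternary carbon; C1 is not touched.

Step 5
Reactants: 8 (R)-2-(2,2-dimethoxyethyl)-2-methylcyclopentan-1-one
Product: 9 {[(5R)-5-(2,2-dimethoxyethyl)-5-methylcyclopent-1-en-1-yl]oxy}trimethylsilane
Conditions: LiN(i-Pr)2, THF, −78 °C; TMSCl, to 0 °C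
Reagents that add atoms: chlorotrimethylsilane, C[Si](C)(C)Cl
Why: Only C4 carries α-hydrogens, so deprotonation and O-silylation can give a single silyl enol ether.

Step 6
Reactants: 10 (E)-but-2-en-1-ol
Product: 11 (E)-but-2-en-1-yl methyl carbonate
Conditions: ClCO2Me, pyridine, CH2Cl2, 0 °C
Reagents that add atoms: methyl chloroformate, COC(Cl)=O
Why: Routine O-acylation of a primary allylic alcohol with a chloroformate gives the carbonate leaving group needed for allyl-metal formation.

Step 7
Reactants: 9 {[(5R)-5-(2,2-dimethoxyethyl)-5-methylcyclopent-1-en-1-yl]oxy}trimethylsilane; 11 (E)-but-2-en-1-yl methyl carbonate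
Product: 12 (2R,5R)-5-[(2R)-but-3-en-2-yl]-2-(2,2-dimethoxyethyl)-2-methylcyclopentan-1-one
Conditions: [Ir(cod)Cl]2 (2 mol %), O,O'-(1,1'-binaphthyl-2,2'-diyl)-N,N-bis(1-phenylethyl)phosphoramidite (4 mol %, antipode that gives 12), CsF (0.4 equiv), ZnF2 (1.5 equiv), DME, 50 °C
Reagents that add atoms: none
Why: Iridium-catalysed branched-selective allylic alkylation of a fluoride-activated silyl enol ether: the cyclometalated Ir–phosphoramidite allyl complex should set C11 by attack at the methyl-substituted terminus anti to the metal, while the enolate should react through its lower face (cis to the C1 methyl, away from the larger acetal arm) to set C4, and the near-neutral medium should spare the new α-stereocenter from epimerisation.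

Step 8
Reactants: 12 (2R,5R)-5-[(2R)-but-3-en-2-yl]-2-(2,2-dimethoxyethyl)-2-methylcyclopentan-1-one; 13 (4-bromobut-1-yn-1-yl)trimethylsilane
Product: 15 (1S,2R,5R)-5-[(2R)-but-3-en-2-yl]-2-(2,2-dimethoxyethyl)-2-methyl-1-[4-(trimethylsilyl)but-3-yn-1-yl]cyclopentan-1-ol, via Grignard reagent 14 (not isolated)
Conditions: Mg, THF, rt (13 to 14); anhydrous CeCl3, THF, −78 °C; then 12, −78 to 0 °C; water work-up
Reagents that add atoms: none
Why: CeCl3-modified Grignard 1,2-addition suppresses enolisation of the hindered ketone, and the nucleophile should enter anti to the branched C4 substituent (the face of the C1 acetal arm, whose oxygens can also guide the metal), giving C5 with the new chain cis to the C10 arm and the hydroxyl cis to the side chain.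

Step 9
Reactants: 15 (1S,2R,5R)-5-[(2R)-but-3-en-2-yl]-2-(2,2-dimethoxyethyl)-2-methyl-1-[4-(trimethylsilyl)but-3-yn-1-yl]cyclopentan-1-ol
Product: 17 (1S,2R,5R)-2-(2,2-dimethoxyethyl)-5-[(2S)-1-hydroxypropan-2-yl]-2-methyl-1-[4-(trimethylsilyl)but-3-yn-1-yl]cyclopentan-1-ol, via hydroxy aldehyde 16 (not isolated)
Conditions: O3, CH2Cl2/MeOH, Sudan Red 7B as end-point indicator, −78 °C; then NaBH4, −78 °C to rt
Reagents that add atoms: ozone, [O-][O+]=O
Why: Ozonolysis with reductive work-up turns the vinyl group into the C12 primary alcohol; the alkene reacts far faster than the silylated alkyne or the acetal, and cold in-situ reduction of the aldehyde (or its cis-fused lactol) leaves the α-centre C11 intact.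

Step 10
Reactants: 17 (1S,2R,5R)-2-(2,2-dimethoxyethyl)-5-[(2S)-1-hydroxypropan-2-yl]-2-methyl-1-[4-(trimethylsilyl)but-3-yn-1-yl]cyclopentan-1-ol
Product: 19 (1S,2R,5R)-5-[(2S)-1-(benzyloxy)propan-2-yl]-1-(but-3-yn-1-yl)-2-(2,2-dimethoxyethyl)-2-methylcyclopentan-1-ol, via silylated alkyne 18 (not isolated)
Conditions: NaH (1.2 equiv), BnBr (1.1 equiv), Bu4NI (cat.), THF, 0 °C to rt; then MeOH, K2CO3, rt
Reagents that add atoms: benzyl bromide, BrCc1ccccc1
Why: Williamson etherification should occur only at the primary alkoxide because the tertiary one is buried between C1 and C4, and methoxide then removes the alkynyl silicon by protodesilylation in the same flask.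

Step 11
Reactants: 19 (1S,2R,5R)-5-[(2S)-1-(benzyloxy)propan-2-yl]-1-(but-3-yn-1-yl)-2-(2,2-dimethoxyethyl)-2-methylcyclopentan-1-ol
Product: 21 (1S,2R,5R)-5-[(2S)-1-(benzyloxy)propan-2-yl]-2-(2,2-dimethoxyethyl)-1-(3-iodobut-3-en-1-yl)-2-methylcyclopentan-1-ol, via alkenylalane 20 (not isolated)
Conditions: NiCl2(dppp) (3 mol %), i-Bu2AlH (2.5 equiv), THF, 0 °C to rt; then N-iodosuccinimide, 0 °C, dark; aq. potassium sodium tartrate
Reagents that add atoms: N-iodosuccinimide, O=C1CCC(=O)N1I
Why: Nickel-catalysed Markovnikov hydroalumination of the terminal alkyne with the bisphosphine complex places aluminium on the internal carbon C8 (the first equivalent of hydride is consumed by the hydroxyl), and iodinolysis of the C–Al bond gives the 2-iodo-1-alkene; in THF the ethers and the acetal should survive.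

Step 12
Reactants: 21 (1S,2R,5R)-5-[(2S)-1-(benzyloxy)propan-2-yl]-2-(2,2-dimethoxyethyl)-1-(3-iodobut-3-en-1-yl)-2-methylcyclopentan-1-ol
Product: 22 2-[(1R,2S,3R)-3-[(2S)-1-(benzyloxy)propan-2-yl]-2-hydroxy-2-(3-iodobut-3-en-1-yl)-1-methylcyclopentyl]acetaldehyde
Conditions: p-TsOH·H2O (cat.), acetone/H2O (10:1), rt
Reagents that add atoms: water, O
Why: Mild acid hydrolysis of the dimethyl acetal frees the C9 aldehyde; the tertiary alcohol is trans to the aldehyde arm and cannot close a trans-fused five/five lactol, so the aldehyde stays open for the next step.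

Step 13
Reactants: 22 2-[(1R,2S,3R)-3-[(2S)-1-(benzyloxy)propan-2-yl]-2-hydroxy-2-(3-iodobut-3-en-1-yl)-1-methylcyclopentyl]acetaldehyde
Product: 23 (3R,3aS,8aR)-3-[(2S)-1-(benzyloxy)propan-2-yl]-8a-methyl-6-methylideneperhydroazulene-3a,7-diol (cis-fused; both epimers at C7, which is C9 in the route locants)
Conditions: CrCl2 (8 equiv), NiCl2 (5 mol %), degassed DMSO, 0.005 M with slow addition of 22, rt
Reagents that add atoms: none
Why: CrCl2 reduces NiCl2 to zerovalent nickel, which inserts into the C8–I bond; transmetalation to trivalent chromium gives an alkenylchromium species that adds to the C9 aldehyde (Nozaki–Hiyama–Kishi reaction; the closest known cases are intramolecular alkenyl iodide–aldehyde couplings that close medium rings carrying an exocyclic methylene next to the new carbinol). The C8–C9 bond forms and the seven-membered carbocycle closes in a 7-exo-trig mode. The new stereocenter C9 is not relied upon: the chromium-bound oxygen should prefer a pseudo-equatorial position away from the C1 methyl, but either epimer is usable because C9 is re-set in steps 15 and 16. What the step needs is chemoselectivity and ring closure over oligomerisation: the alkenylchromium reagent adds only to the aldehyde and tolerates the free tertiary alcohol and the benzyl ether. The two reacting arms (C6–C7–C8 on C5 and C10–C9 on C1) are cis on the cyclopentane, which together with high dilution favours cyclisation.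

Step 14
Reactants: 23 (3R,3aS,8aR)-3-[(2S)-1-(benzyloxy)propan-2-yl]-8a-methyl-6-methylideneperhydroazulene-3a,7-diol
Product: 25 (3R,3aS,6S,8aR)-3-[(2S)-1-(benzyloxy)propan-2-yl]-6,8a-dimethyl-3a,6-epoxyperhydroazulen-7-ol (both C7 epimers), via alkylmercury trifluoroacetate 24 (not isolated)
Conditions: Hg(OCOCF3)2 (1.1 equiv), THF, 0 °C; then aq. NaOH, NaBH4, 0 °C
Reagents that add atoms: none
Why: Intramolecular oxymercuration (Markovnikov, 5-exo-trig) lets the C5 hydroxyl attack C8 of the mercurinium ion, and reductive demercuration turns the CH2Hg group into the C8 methyl; the C8 configuration is fixed because the tethered oxygen can only reach C8 from the face on which it sits.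

Step 15
Reactants: 25 (3R,3aS,6S,8aR)-3-[(2S)-1-(benzyloxy)propan-2-yl]-6,8a-dimethyl-3a,6-epoxyperhydroazulen-7-ol
Product: 26 (3R,3aS,6S,8aR)-3-[(2S)-1-(benzyloxy)propan-2-yl]-6,8a-dimethyl-3a,6-epoxyperhydroazulen-7-one
Conditions: Dess–Martin periodinane, NaHCO3, CH2Cl2, rt
Reagents that add atoms: none
Why: Dess–Martin oxidation of the only free hydroxyl merges both C9 epimers into one ketone without touching the ethers.

Step 16
Reactants: 26 (3R,3aS,6S,8aR)-3-[(2S)-1-(benzyloxy)propan-2-yl]-6,8a-dimethyl-3a,6-epoxyperhydroazulen-7-one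
Product: 27 (3R,3aS,6S,7S,8aR)-3-[(2S)-1-(benzyloxy)propan-2-yl]-6,8a-dimethyl-3a,6-epoxyperhydroazulen-7-ol
Conditions: Al(Oi-Pr)3, i-PrOH/toluene, reflux, prolonged, trace acetone retained
Reagents that add atoms: none
Why: Meerwein–Ponndorf–Verley reduction is reversible (Oppenauer back-reaction), so the alcohol should settle at the thermodynamic C9 epimer: the equatorial hydroxyl on the chair oxane ring, because the axial one would be syn-diaxial to the C1 methyl.

Step 17
Reactants: 27 (3R,3aS,6S,7S,8aR)-3-[(2S)-1-(benzyloxy)propan-2-yl]-6,8a-dimethyl-3a,6-epoxyperhydroazulen-7-ol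
Product: 28 (3R,3aS,6S,7S,8aR)-3-[(2S)-1-hydroxypropan-2-yl]-6,8a-dimethyl-3a,6-epoxyperhydroazulen-7-ol
Conditions: H2 (1 atm), Pd/C, EtOH, rt
Reagents that add atoms: none
Why: Catalytic hydrogenolysis removes the benzyl ether; the molecule holds no other reducible group.

Step 18
Reactants: 28 (3R,3aS,6S,7S,8aR)-3-[(2S)-1-hydroxypropan-2-yl]-6,8a-dimethyl-3a,6-epoxyperhydroazulen-7-ol; 29 vanillic acid
Product: 30 (2S)-2-[(3R,3aS,6S,7S,8aR)-7-hydroxy-6,8a-dimethyl-3a,6-epoxyperhydroazulen-3-yl]propyl 4-hydroxy-3-methoxybenzoate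
Conditions: PPh3, DIAD, THF, 0 °C to rt
Reagents that add atoms: none
Why: Mitsunobu esterification should activate only the unhindered primary C12 hydroxyl (the C9 hydroxyl sits next to a quaternary carbon), and the carboxylate, far more acidic than the phenol, is the nucleophile, so neither the phenol nor C9 needs protection; substitution occurs at a CH2 group and no stereocenter is affected.

**Compound list**

1 | 2-methylcyclopentan-1-one | CC1CCCC1=O | starting material
2 | trimethyl[(2-methylcyclopent-1-en-1-yl)oxy]silane | C[Si](C)(C)OC1=C(C)CCC1 | intermediate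
3 | allyl chloroformate | C=CCOC(Cl)=O | starting material
4 | lithium 2-methylcyclopent-1-en-1-olate (not isolated) | [Li+].[O-]C1=C(C)CCC1 | intermediate
5 | allyl 2-methylcyclopent-1-en-1-yl carbonate | C=CCOC(=O)OC1=C(C)CCC1 | intermediate
6 | (R)-2-methyl-2-(prop-2-en-1-yl)cyclopentan-1-one | O=C1[C@@](C)(CC=C)CCC1 | intermediate
7 | (R)-2-(1-methyl-2-oxocyclopentyl)acetaldehyde (not isolated) | O=C1[C@@](C)(CC=O)CCC1 | intermediate
8 | (R)-2-(2,2-dimethoxyethyl)-2-methylcyclopentan-1-one | O=C1[C@@](C)(CC(OC)OC)CCC1 | intermediate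
9 | {[(5R)-5-(2,2-dimethoxyethyl)-5-methylcyclopent-1-en-1-yl]oxy}trimethylsilane | COC(OC)C[C@@]1(C)CCC=C1O[Si](C)(C)C | intermediate
10 | (E)-but-2-en-1-ol | C/C=C/CO | starting material
11 | (E)-but-2-en-1-yl methyl carbonate | C/C=C/COC(=O)OC | intermediate
12 | (2R,5R)-5-[(2R)-but-3-en-2-yl]-2-(2,2-dimethoxyethyl)-2-methylcyclopentan-1-one | C=C[C@@H](C)[C@H]1CC[C@](C)(CC(OC)OC)C1=O | intermediate
13 | (4-bromobut-1-yn-1-yl)trimethylsilane | C[Si](C)(C)C#CCCBr | starting material
14 | [4-(trimethylsilyl)but-3-yn-1-yl]magnesium bromide (not isolated) | C[Si](C)(C)C#CCC[Mg]Br | intermediate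
15 | (1S,2R,5R)-5-[(2R)-but-3-en-2-yl]-2-(2,2-dimethoxyethyl)-2-methyl-1-[4-(trimethylsilyl)but-3-yn-1-yl]cyclopentan-1-ol | C=C[C@@H](C)[C@H]1CC[C@](C)(CC(OC)OC)[C@]1(O)CCC#C[Si](C)(C)C | intermediate
16 | (2S)-2-[(1R,2S,3R)-3-(2,2-dimethoxyethyl)-2-hydroxy-3-methyl-2-[4-(trimethylsilyl)but-3-yn-1-yl]cyclopentyl]propanal (not isolated; in equilibrium with its lactol) | O=C[C@@H](C)[C@H]1CC[C@](C)(CC(OC)OC)[C@]1(O)CCC#C[Si](C)(C)C | intermediate
17 | (1S,2R,5R)-2-(2,2-dimethoxyethyl)-5-[(2S)-1-hydroxypropan-2-yl]-2-methyl-1-[4-(trimethylsilyl)but-3-yn-1-yl]cyclopentan-1-ol | OC[C@@H](C)[C@H]1CC[C@](C)(CC(OC)OC)[C@]1(O)CCC#C[Si](C)(C)C | intermediate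
18 | (1S,2R,5R)-5-[(2S)-1-(benzyloxy)propan-2-yl]-2-(2,2-dimethoxyethyl)-2-methyl-1-[4-(trimethylsilyl)but-3-yn-1-yl]cyclopentan-1-ol (not isolated) | c1ccccc1COC[C@@H](C)[C@H]2CC[C@](C)(CC(OC)OC)[C@]2(O)CCC#C[Si](C)(C)C | intermediate
19 | (1S,2R,5R)-5-[(2S)-1-(benzyloxy)propan-2-yl]-1-(but-3-yn-1-yl)-2-(2,2-dimethoxyethyl)-2-methylcyclopentan-1-ol | c1ccccc1COC[C@@H](C)[C@H]2CC[C@](C)(CC(OC)OC)[C@]2(O)CCC#C | intermediate
20 | diisobutylaluminium alkoxide of 19 carrying a 3-(diisobutylalumanyl)but-3-en-1-yl arm (not isolated) | c1ccccc1COC[C@@H](C)[C@H]2CC[C@](C)(CC(OC)OC)[C@]2(O[Al](CC(C)C)CC(C)C)CCC(=C)[Al](CC(C)C)CC(C)C | intermediate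
21 | (1S,2R,5R)-5-[(2S)-1-(benzyloxy)propan-2-yl]-2-(2,2-dimethoxyethyl)-1-(3-iodobut-3-en-1-yl)-2-methylcyclopentan-1-ol | c1ccccc1COC[C@@H](C)[C@H]2CC[C@](C)(CC(OC)OC)[C@]2(O)CCC(I)=C | intermediate
22 | 2-[(1R,2S,3R)-3-[(2S)-1-(benzyloxy)propan-2-yl]-2-hydroxy-2-(3-iodobut-3-en-1-yl)-1-methylcyclopentyl]acetaldehyde | c1ccccc1COC[C@@H](C)[C@H]2CC[C@](C)(CC=O)[C@]2(O)CCC(I)=C | intermediate
23 | (3R,3aS,8aR)-3-[(2S)-1-(benzyloxy)propan-2-yl]-8a-methyl-6-methylideneperhydroazulene-3a,7-diol (both C7 epimers) | c1ccccc1COC[C@@H](C)[C@H]2CC[C@]3(C)CC(O)C(=C)CC[C@]23O | intermediate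
24 | trifluoroacetoxymercuriomethyl precursor of 25: C8–CH2HgOCOCF3 on the closed 5,8-ether (both C9 epimers; not isolated) | c1ccccc1COC[C@@H](C)[C@H]2CC[C@]3(C)CC(O)[C@]4(C[Hg]OC(=O)C(F)(F)F)CC[C@]23O4 | intermediate
25 | (3R,3aS,6S,8aR)-3-[(2S)-1-(benzyloxy)propan-2-yl]-6,8a-dimethyl-3a,6-epoxyperhydroazulen-7-ol (both C7 epimers) | c1ccccc1COC[C@@H](C)[C@H]2CC[C@]3(C)CC(O)[C@]4(C)CC[C@]23O4 | intermediate
26 | (3R,3aS,6S,8aR)-3-[(2S)-1-(benzyloxy)propan-2-yl]-6,8a-dimethyl-3a,6-epoxyperhydroazulen-7-one | c1ccccc1COC[C@@H](C)[C@H]2CC[C@]3(C)CC(=O)[C@]4(C)CC[C@]23O4 | intermediate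
27 | (3R,3aS,6S,7S,8aR)-3-[(2S)-1-(benzyloxy)propan-2-yl]-6,8a-dimethyl-3a,6-epoxyperhydroazulen-7-ol | c1ccccc1COC[C@@H](C)[C@H]2CC[C@]3(C)C[C@H](O)[C@]4(C)CC[C@]23O4 | intermediate
28 | (3R,3aS,6S,7S,8aR)-3-[(2S)-1-hydroxypropan-2-yl]-6,8a-dimethyl-3a,6-epoxyperhydroazulen-7-ol | OC[C@@H](C)[C@H]1CC[C@]2(C)C[C@H](O)[C@]3(C)CC[C@]12O3 | intermediate
29 | vanillic acid (4-hydroxy-3-methoxybenzoic acid) | COc1cc(C(=O)O)ccc1O | starting material
30 | (2S)-2-[(3R,3aS,6S,7S,8aR)-7-hydroxy-6,8a-dimethyl-3a,6-epoxyperhydroazulen-3-yl]propyl 4-hydroxy-3-methoxybenzoate | COc1cc(C(=O)OC[C@@H](C)[C@H]2CC[C@]3(C)C[C@H](O)[C@]4(C)CC[C@]23O4)ccc1O | target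

**Step count and risks**

Total steps: 18. Longest linear sequence: 17 (steps 1–5 and 7–18; step 6 prepares the crotyl carbonate).

Most likely to fail:

1. Step 7. The small methyl-substituted allyl unit may erode branched selectivity. More seriously, the relative topicity between the enolate face and the allyl face (C4 against C11) may come out wrong, or C4 may epimerise. The fallback sets out from 8 and returns at 17; it relays C11 through a bicyclic lactone instead of relying on the catalyst for it.
   - O-acylation of 8 (LiN(SiMe3)2, then allyl chloroformate, THF, −78 °C) would give allyl (5R)-5-(2,2-dimethoxyethyl)-5-methylcyclopent-1-en-1-yl carbonate F1.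
   - Decarboxylative asymmetric allylation under neutral conditions (Pd2(dba)3·CHCl3, a C2-symmetric bis(2-diphenylphosphinobenzamide) ligand of trans-1,2-diamine type, dioxane, rt) would give the α-allyl ketone F2, with C4 set by the ligand alone.
   - Addition of 14 with CeCl3, anti to the allyl group, would give the tertiary alcohol F3.
   - Ozonolysis (O3, then Me2S) would give the lactol F4, which closes cis-fused onto the C5 hydroxyl; oxidation with PhI(OAc)2 and catalytic TEMPO would give the γ-lactone F5.
   - Enolate methylation (LiN(i-Pr)2, MeI, −78 °C) should occur on the convex face and give the 11-epi lactone F6.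
   - Re-enolisation and kinetic protonation from the same convex face (LiN(i-Pr)2, then 2,6-di-tert-butyl-4-methylphenol, −78 °C) should put the methyl on the concave face, as in the target, giving lactone F7.
   - LiAlH4 reduction of F7 would give diol 17.

2. Step 13. Intermolecular coupling and oligomerisation, or protodeiodination of the alkenylmetal, may compete with a slow seven-membered closure. The fallback sets out from 19 and returns at 23; it forms the same C8–C9 bond without an alkenyl iodide or chromium.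
   - Acetal hydrolysis of 19 (p-TsOH, aqueous acetone) would give the alkynyl aldehyde F8.
   - Nickel-catalysed reductive alkyne–aldehyde cyclisation (Ni(cod)2, 1,3-dimesitylimidazol-2-ylidene, Et3SiH, THF, rt) should join the aldehyde carbon to the internal alkyne carbon and give the silyl ether F9 with the exocyclic methylene.
   - Bu4NF would then give 23.

3. Step 11. Markovnikov regiocontrol may be lost, or the aluminium hydride may reductively open the dimethyl acetal, helped by the neighbouring aluminium alkoxide. The fallback sets out from 19 and returns at 21.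
   - Stannylcupration of the terminal alkyne (Me3SnCu·SMe2, THF, MeOH, −78 °C) would place tin on the internal carbon and give the 2-(trimethylstannyl)alkene F10.
   - Iododestannylation (I2, CH2Cl2, 0 °C) would give 21.

Further compounds
F1 | step 7 | allyl (5R)-5-(2,2-dimethoxyethyl)-5-methylcyclopent-1-en-1-yl carbonate | C=CCOC(=O)OC1=CCC[C@]1(C)CC(OC)OC
F2 | step 7 | (2R,5R)-2-(2,2-dimethoxyethyl)-2-methyl-5-(prop-2-en-1-yl)cyclopentan-1-one | C=CC[C@H]1CC[C@](C)(CC(OC)OC)C1=O
F3 | step 7 | (1S,2R,5R)-2-(2,2-dimethoxyethyl)-2-methyl-5-(prop-2-en-1-yl)-1-[4-(trimethylsilyl)but-3-yn-1-yl]cyclopentan-1-ol | C=CC[C@H]1CC[C@](C)(CC(OC)OC)[C@]1(O)CCC#C[Si](C)(C)C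
F4 | step 7 | cis-fused lactol: C12 hemiacetal closed onto the C5 oxygen (anomers) | OC1C[C@H]2CC[C@](C)(CC(OC)OC)[C@@]2(CCC#C[Si](C)(C)C)O1
F5 | step 7 | cis-fused γ-lactone: C12 carbonyl, C11 methylene | O=C1C[C@H]2CC[C@](C)(CC(OC)OC)[C@@]2(CCC#C[Si](C)(C)C)O1
F6 | step 7 | 11-epi α-methyl lactone (methyl on the convex face) | O=C1[C@H](C)[C@H]2CC[C@](C)(CC(OC)OC)[C@@]2(CCC#C[Si](C)(C)C)O1
F7 | step 7 | α-methyl lactone with the C11 configuration of the target (methyl on the concave face) | O=C1[C@@H](C)[C@H]2CC[C@](C)(CC(OC)OC)[C@@]2(CCC#C[Si](C)(C)C)O1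
F8 | step 13 | 2-[(1R,2S,3R)-3-[(2S)-1-(benzyloxy)propan-2-yl]-2-(but-3-yn-1-yl)-2-hydroxy-1-methylcyclopentyl]acetaldehyde | c1ccccc1COC[C@@H](C)[C@H]2CC[C@](C)(CC=O)[C@]2(O)CCC#C
F9 | step 13 | C9 triethylsilyl ether of 23 (both C9 epimers) | c1ccccc1COC[C@@H](C)[C@H]2CC[C@]3(C)CC(O[Si](CC)(CC)CC)C(=C)CC[C@]23O
F10 | step 11 | (1S,2R,5R)-5-[(2S)-1-(benzyloxy)propan-2-yl]-2-(2,2-dimethoxyethyl)-2-methyl-1-[3-(trimethylstannyl)but-3-en-1-yl]cyclopentan-1-ol | c1ccccc1COC[C@@H](C)[C@H]2CC[C@](C)(CC(OC)OC)[C@]2(O)CCC(=C)[Sn](C)(C)C
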